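Larch, at 0.417 min, already held 10.5% of its charge as neither L nor D, and at 5.00 min that share was still 10.4%.

| flask | L | Q | E | remark | time |
|---|---|---|---|---|---|
| larch | 0.47 mM | 1 mM | 9 µM | run made earlier |  |
| alder | 1.5 mM | 1 mM | 9 µM | run made earlier |  |
| birch | 4.2 mM | 1 mM | 9 µM | run made earlier |  |
| north-east | 0.50 mM | 1.00 mM | 9.0 µM |  | 5.0 min |
| south-west | 1.0 mM | 1.00 mM | 9.0 µM |  | 5.0 min |
| west | 2.0 mM | 1.00 mM | 9.0 µM |  | 5.0 min |
| south | 4.0 mM | 1.00 mM | 9.0 µM |  | 5.0 min |

- larch (time / min: D / %, L / %): 0.417: 2.7, 86.8; 0.833: 5.6, 84.8; 1.33: 7.4, 79.8; 2.50: 15.8, 73.6; 5.00: 37.1, 52.5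
- alder (time / min: D / %, L / %): 1.00: 3.1, 95.3; 2.00: 2.8, 92.8; 3.00: 5.7, 90.7; 4.00: 10.5, 86.7; 5.00: 12.2, 85.3
- birch (time / min: D / %, L / %): 0.417: 0, 97.8; 1.33: 0.6, 98.3; 2.50: 0.9, 96.9; 4.00: 2.3, 95.7; 5.00: 3.5, 94.7

(readings scatter by 1 percentage point)

- given per volume of solution although it is solid: L
- the analysis behind the earlier runs scatters by 1 percentage point, standard deviation
- at the start none of L is in solution
- "hardly changes" means that all values lie within two and a half points (for a concentration: within two and a half percent of the largest)

- [D] at the end for north-east, south-west, west, south, in this order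
- how the row runs (falls all the way / rises, then falls / falls, then rises / hardly changes / rises all the way)

What is that missing share? The solution starts without L, so it is read here as dissolved L, filled early and then steady. Multiplied by the charge, it comes to 0.0489 mM in larch, 0.0375 mM in alder and 0.0756 mM in birch. As a fraction of the charge, the missing share at 5.00 min is smaller in birch than in larch, and dissolving is taken here as a fast step that reaches a steady level early.

Does D follow the charge? Take the output, the fraction of the charge that is D at 5.0 min multiplied by the charge 0.174 mM: larch gives 0.174 mM, alder 0.183 mM and birch 0.147 mM. One point of scatter is worth 0.0420 mM in birch, more than its shortfall from larch, so the output reads as zero order in the charge.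

Does solid last? North-east carries more L than larch. The output takes 34.9% of its charge and the dissolved part 9.78%, which leaves 55.4% as L. South-west, west and south carry more L than north-east, so my own reckoning is a flat row at 0.174 mM.

The forecast differs: 0.18 mM, 0.175 mM, 0.165 mM, 0.14 mM, falls all the way, on this ground: “Heavy solid loading therefore seems to slow things modestly”.

The flasks give 0.173 mM, 0.173 mM, 0.173 mM, 0.173 mM: the row hardly changes.

    Z + E ⇌ X (K = 4.40 × 10⁵ M⁻¹, k = 2200 M⁻¹ s⁻¹)
    X → E + D (k = 0.590 s⁻¹)
    Q + E ⇌ G (K = 1500 M⁻¹, k = 1800 M⁻¹ s⁻¹)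
    G → E + J (k = 0.880 s⁻¹)
    L ⇌ Z, rate k5*(cs5 - [Z]) while solid is left; crystals form when [Z] > cs5 (solubility = 0.0510 mM, k = 0.540 s⁻¹)

The output over the charge gives 34.9% for north-east, which holds 34.6% as D, and 4.36% for south, which holds 4.32%. Going into solution has the rate constant 0.54 s⁻¹, while uptake of Z by E, with the whole charge of E counted as free, has 0.0198 s⁻¹, smaller by a factor of 27.3. At 5.00 min, Z stands at 9.95% of the north-east charge and 1.24% of the south charge, which is 0.0497 mM and 0.0497 mM against a solubility of 0.051 mM.

The earlier runs and the new flask were computed with constants of no real substance; scatter was added.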